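**Retrosynthetic overview**

1. Target 34 ← tris-MOM flavanone 33 ← 3-aryl-3-aryloxypropanoic acid 31: ring C is closed last by Friedel–Crafts acylation (C4–C4a), then all MOM groups are removed.
2. Ring A of 31 ← alkynyl ether 19 + vinylketene from diazo ketone 22: C7–C8 and C4a–C8a by [2+2] cycloaddition, C6–C7 by six-electron electrocyclisation.
3. 19 ← (S)-alcohol 11 + trichloroethylene 12 + prenyl bromide 16; C2 is set by asymmetric transfer hydrogenation of β-keto ester 8; ring B comes from bromocatechol aldehyde 1 by MOM protection and Stille prenylation.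
4. Feature used: on ring A the C7 hydroxyl, the C8 prenyl group and the C8a–O1 oxygen sit on three adjacent carbons (a 2-alkylresorcinol), the pattern a ketene–alkoxyalkyne annulation delivers, and the alkoxy oxygen of the alkyne is O1 already bonded to stereocentre C2.
5. Ring order: B (purchased arene), A (step 12), C (step 16).

Key step: step 12

Remark: Ar = 3,4-bis(methoxymethoxy)-5-(3-methylbut-2-en-1-yl)phenyl. The side-chain hydroxyl is carried as a triisopropylsilyl ether, because a smaller silyl group could migrate to the neighbouring potassium alkoxide of step 8. Diazomethane is generated from a commercial N-nitroso precursor.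

**Route**

Step 1
Reactants: 1 3-bromo-4,5-dihydroxybenzaldehyde
Product: 2 3-bromo-4,5-bis(methoxymethoxy)benzaldehyde
Conditions: MOMCl (2.6 equiv), i-Pr2NEt, CH2Cl2, 0 → 20 °C
Reagents that add atoms: chloromethyl methyl ether, COCCl
Why: O-alkylation of both phenols by the reactive chloromethyl ether under amine base (MOM protection) should proceed cleanly, the aldehyde and the aryl bromide being inert.

Step 2
Reactants: 2 3-bromo-4,5-bis(methoxymethoxy)benzaldehyde; 3 tributyl(3-methylbut-2-en-1-yl)stannane
Product: 4 3,4-bis(methoxymethoxy)-5-(3-methylbut-2-en-1-yl)benzaldehyde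
Conditions: Pd(PPh3)4 (5 mol%), DMF, 95 °C
Reagents that add atoms: none
Why: Stille coupling, in which zerovalent palladium inserts into the C–Br bond and the allylic stannane transfers its prenyl group, should give the linear prenyl arene by reductive elimination at the unhindered primary terminus, with aldehyde and MOM ethers tolerated under the neutral conditions.

Step 3
Reactants: 4 3,4-bis(methoxymethoxy)-5-(3-methylbut-2-en-1-yl)benzaldehyde; 5 ethyl acetate
Product: 7 ethyl (±)-3-Ar-3-hydroxypropanoate, via lithium enolate of ethyl acetate 6 (not isolated)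
Conditions: LiN(i-Pr)2, THF, −78 °C, then 4; aq. NH4Cl
Reagents that add atoms: none
Why: Aldol addition of the preformed lithium ester enolate to the non-enolisable aryl aldehyde at low temperature is reliable, and the racemic carbinol is erased in step 4.

Step 4
Reactants: 7 ethyl (±)-3-Ar-3-hydroxypropanoate
Product: 8 ethyl 3-Ar-3-oxopropanoate
Conditions: Dess–Martin periodinane, CH2Cl2, 0 → 20 °C
Reagents that add atoms: none
Why: Dess–Martin oxidation of the secondary benzylic alcohol should give the β-keto ester without touching the trisubstituted alkene or the acetals.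

Step 5
Reactants: 8 ethyl 3-Ar-3-oxopropanoate
Product: 9 ethyl (3S)-3-Ar-3-hydroxypropanoate
Conditions: RuCl[(S,S)-TsDPEN](p-cymene) (1 mol%), HCO2H/Et3N (5:2), 40 °C
Reagents that add atoms: none
Why: Noyori asymmetric transfer hydrogenation, in which the (S,S)-diamine ruthenium hydride delivers hydride to the face of the aryl ketone fixed by the arene–CH/π contact of the six-membered transition state, should set the (S)-carbinol as for aryl alkyl ketones, and isolated alkenes are not reduced.

Step 6
Reactants: 9 ethyl (3S)-3-Ar-3-hydroxypropanoate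
Product: 10 (1S)-1-Ar-propane-1,3-diol
Conditions: LiAlH4, THF, 0 °C
Reagents that add atoms: none
Why: Hydride reduction of the ester to the primary alcohol does not involve the stereocentre, and MOM ethers and the alkene are inert.

Step 7
Reactants: 10 (1S)-1-Ar-propane-1,3-diol
Product: 11 (1S)-1-Ar-3-[(triisopropylsilyl)oxy]propan-1-ol
Conditions: i-Pr3SiCl (1.1 equiv), imidazole, CH2Cl2, 0 → 20 °C
Reagents that add atoms: chlorotriisopropylsilane, CC(C)[Si](Cl)(C(C)C)C(C)C
Why: Silylation with the bulky chlorosilane should occur at the primary hydroxyl in strong preference to the hindered secondary benzylic one.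

Step 8
Reactants: 11 (1S)-1-Ar-3-[(triisopropylsilyl)oxy]propan-1-ol; 12 trichloroethylene
Product: 15 (S)-(E)-1,2-dichlorovinyl ether of 11, via potassium alkoxide 13 (not isolated), via dichloroacetylene 14 (not isolated)
Conditions: KH (2 equiv), THF, 0 °C; 12 (1.2 equiv), −50 → 20 °C
Reagents that add atoms: none
Why: The alkoxide dehydrochlorinates trichloroethylene to dichloroacetylene and adds to it in anti fashion to give the (E)-dichlorovinyl ether (the established dichlorovinyl ether route to alkynyl ethers), and since the C2–O bond is never broken the configuration is kept.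

Step 9
Reactants: 15 (S)-(E)-1,2-dichlorovinyl ether of 11; 16 prenyl bromide (1-bromo-3-methylbut-2-ene)
Product: 19 (S)-1-Ar-1-[(5-methylhex-4-en-1-yn-1-yl)oxy]-3-[(triisopropylsilyl)oxy]propane, via chloroalkynyl ether 17 (not isolated), via lithium acetylide 18 (not isolated)
Conditions: n-BuLi (2.3 equiv), THF, −78 → −40 °C; 16, DMPU, −78 → 0 °C; cold work-up, Et3N-washed silica
Reagents that add atoms: none
Why: Deprotonation with β-elimination gives the chloroalkyne, chlorine–lithium exchange gives the lithium alkoxyacetylide, and SN2 alkylation at the primary carbon of the allylic bromide in the presence of DMPU should give the internal alkynyl ether, which is kept at or below 0 °C to avoid retro-ene and sigmatropic loss.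

Step 10
Reactants: 20 3-chloropropanoyl chloride
Product: 21 4-chloro-1-diazobutan-2-one
Conditions: CH2N2 (3 equiv), Et2O, 0 °C
Reagents that add atoms: diazomethane, C=[N+]=[N-]
Why: Acylation of diazomethane by the acid chloride (first stage of the Arndt–Eistert sequence) gives the diazomethyl ketone, a second equivalent of diazomethane taking up the hydrogen chloride.

Step 11
Reactants: 21 4-chloro-1-diazobutan-2-one
Product: 22 1-diazobut-3-en-2-one
Conditions: DBU (1.05 equiv), Et2O, 0 °C; filtered, used as a cold solution in the dark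
Reagents that add atoms: none
Why: E1cB dehydrochlorination of the β-chloro ketone by the amidine base should give the vinyl diazomethyl ketone, and unmasking the alkene only after the diazo group is in place avoids the dipolar cycloaddition that diazomethane would undergo with an acryloyl chloride.

Step 12
Reactants: 19 (S)-1-Ar-1-[(5-methylhex-4-en-1-yn-1-yl)oxy]-3-[(triisopropylsilyl)oxy]propane; 22 1-diazobut-3-en-2-one
Product: 27 3-{(1S)-1-Ar-3-[(triisopropylsilyl)oxy]propoxy}-2-(3-methylbut-2-en-1-yl)phenol, via vinylketene 23 (not isolated), via vinylcyclobutenone 24 (not isolated), via dienylketene 25 (not isolated), via cyclohexadienone 26 (not isolated)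
Conditions: 22 (2.5 equiv, slow addition), hν (medium-pressure Hg lamp, Pyrex filter), degassed CH2Cl2, 20 °C; then toluene, 80 °C; K2CO3, MeOH, 0 °C (work-up)
Reagents that add atoms: none
Why: Light expels dinitrogen from 22 and the vinyl group shifts to the carbene carbon (Wolff rearrangement) to give vinylketene 23; the prenyl-bearing, nucleophilic carbon of the alkynyl ether then bonds to the ketene carbonyl carbon (C7–C8) and the oxygen-bearing carbon closes onto the ketene α-carbon (C8a–C4a) in a [2+2] cycloaddition to cyclobutenone 24. Four-electron electrocyclic opening of 24, driven by ring strain and helped by the continued irradiation and the final warming, gives dienylketene 25. Ring A closes by six-electron electrocyclisation of 25 (C6–C7) to dienone 26, which tautomerises to the phenol. The closest known reaction type is the Danheiser benzannulation in its photochemical diazo ketone form with alkoxy- and silyloxyalkynes as ketenophiles. No stereocentre is created (the ring carbon of 24 that carries the vinyl group is transient), and C2 keeps its (S) configuration because none of its bonds is touched. The step needs regioselectivity, secured by the polarisation of the alkynyl ether (prenyl can only end at C8 and O1 at C8a), and chemoselectivity for cycloaddition over retro-ene or sigmatropic loss of the secondary benzylic alkynyl ether, secured by generating the ketene at 20 °C and warming only after the alkyne is consumed; slow addition of 22 limits ketene dimerisation and the methanolysis returns any phenol acylated by surplus ketene.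

Step 13
Reactants: 27 3-{(1S)-1-Ar-3-[(triisopropylsilyl)oxy]propoxy}-2-(3-methylbut-2-en-1-yl)phenol
Product: 28 methoxymethyl ether of 27
Conditions: MOMCl, i-Pr2NEt, CH2Cl2, 0 → 20 °C
Reagents that add atoms: chloromethyl methyl ether, COCCl
Why: MOM protection of the new C7 phenol keeps ring A electron-rich for step 16 and shields it from the oxidant of step 15.

Step 14
Reactants: 28 methoxymethyl ether of 27
Product: 29 (3S)-3-Ar-3-[3-(methoxymethoxy)-2-(3-methylbut-2-en-1-yl)phenoxy]propan-1-ol
Conditions: Bu4NF, THF, 20 °C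
Reagents that add atoms: none
Why: Fluoride cleaves the Si–O bond of the primary silyl ether, while aryl MOM ethers, the benzylic aryl ether and the alkenes are inert.

Step 15
Reactants: 29 (3S)-3-Ar-3-[3-(methoxymethoxy)-2-(3-methylbut-2-en-1-yl)phenoxy]propan-1-ol
Product: 31 (3S)-3-Ar-3-[3-(methoxymethoxy)-2-(3-methylbut-2-en-1-yl)phenoxy]propanoic acid, via aldehyde 30 (not isolated)
Conditions: TEMPO (20 mol%), PhI(OAc)2 (2.2 equiv), MeCN/H2O (1:1), 20 °C
Reagents that add atoms: water, O
Why: Oxoammonium-mediated oxidation takes the primary alcohol to the aldehyde, whose hydrate is oxidised on to the acid, and the near-neutral medium should avoid β-elimination of the aryloxy group and leave the alkenes alone.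

Step 16
Reactants: 31 (3S)-3-Ar-3-[3-(methoxymethoxy)-2-(3-methylbut-2-en-1-yl)phenoxy]propanoic acid
Product: 33 (2S)-2-Ar-7-(methoxymethoxy)-8-(3-methylbut-2-en-1-yl)-2,3-dihydro-4H-chromen-4-one, via mixed anhydride 32 (not isolated)
Conditions: (CF3CO)2O (1.5 equiv), CH2Cl2, 0 °C
Reagents that add atoms: none
Why: Intramolecular Friedel–Crafts acylation through the mixed trifluoroacetic anhydride should close ring C at C4a, which is ortho to O1, para to the C7 MOM ether and the only position the tether reaches through a six-membered transition state, so no strong Lewis acid is needed and C2 is not part of the reacting bonds.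

Step 17
Reactants: 33 (2S)-2-Ar-7-(methoxymethoxy)-8-(3-methylbut-2-en-1-yl)-2,3-dihydro-4H-chromen-4-one
Product: 34 (2S)-2-[3,4-dihydroxy-5-(3-methylbut-2-en-1-yl)phenyl]-7-hydroxy-8-(3-methylbut-2-en-1-yl)-2,3-dihydro-4H-chromen-4-one
Conditions: HCl (3 M aq.), MeOH, 45 °C
Reagents that add atoms: none
Why: Acid-catalysed acetal exchange with methanol removes the three MOM groups under conditions commonly used on ortho-prenylated flavanones, which should spare the prenyl groups and the C2 configuration.

**Compound list**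

1 | 3-bromo-4,5-dihydroxybenzaldehyde | O=Cc1cc(O)c(O)c(Br)c1 | starting material
2 | 3-bromo-4,5-bis(methoxymethoxy)benzaldehyde | O=Cc1cc(OCOC)c(OCOC)c(Br)c1 | intermediate
3 | tributyl(3-methylbut-2-en-1-yl)stannane | CCCC[Sn](CCCC)(CCCC)CC=C(C)C | starting material
4 | 3,4-bis(methoxymethoxy)-5-(3-methylbut-2-en-1-yl)benzaldehyde | CC(C)=CCc1cc(C=O)cc(OCOC)c1OCOC | intermediate
5 | ethyl acetate | CCOC(C)=O | starting material
6 | lithium enolate of ethyl acetate (formed in the flask) | [Li]OC(=C)OCC | intermediate
7 | ethyl (±)-3-Ar-3-hydroxypropanoate | CC(C)=CCc1cc(C(O)CC(=O)OCC)cc(OCOC)c1OCOC | intermediate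
8 | ethyl 3-Ar-3-oxopropanoate | CC(C)=CCc1cc(C(=O)CC(=O)OCC)cc(OCOC)c1OCOC | intermediate
9 | ethyl (3S)-3-Ar-3-hydroxypropanoate | CC(C)=CCc1cc([C@H](CC(=O)OCC)O)cc(OCOC)c1OCOC | intermediate
10 | (1S)-1-Ar-propane-1,3-diol | CC(C)=CCc1cc([C@H](CCO)O)cc(OCOC)c1OCOC | intermediate
11 | (1S)-1-Ar-3-[(triisopropylsilyl)oxy]propan-1-ol | CC(C)=CCc1cc([C@H](CCO[Si](C(C)C)(C(C)C)C(C)C)O)cc(OCOC)c1OCOC | intermediate
12 | trichloroethylene | ClC=C(Cl)Cl | starting material
13 | potassium alkoxide of 11 (formed in the flask) | CC(C)=CCc1cc([C@H](CCO[Si](C(C)C)(C(C)C)C(C)C)O[K])cc(OCOC)c1OCOC | intermediate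
14 | dichloroacetylene (formed in the flask) | ClC#CCl | intermediate
15 | (S)-(E)-1,2-dichlorovinyl ether of 11 | CC(C)=CCc1cc([C@H](CCO[Si](C(C)C)(C(C)C)C(C)C)O/C(Cl)=C\Cl)cc(OCOC)c1OCOC | intermediate
16 | prenyl bromide (1-bromo-3-methylbut-2-ene) | CC(C)=CCBr | starting material
17 | (S)-chloroethynyl ether of 11 (formed in the flask) | CC(C)=CCc1cc([C@H](CCO[Si](C(C)C)(C(C)C)C(C)C)OC#CCl)cc(OCOC)c1OCOC | intermediate
18 | (S)-lithium acetylide of the ethynyl ether of 11 (formed in the flask) | CC(C)=CCc1cc([C@H](CCO[Si](C(C)C)(C(C)C)C(C)C)OC#C[Li])cc(OCOC)c1OCOC | intermediate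
19 | (S)-1-Ar-1-[(5-methylhex-4-en-1-yn-1-yl)oxy]-3-[(triisopropylsilyl)oxy]propane | CC(C)=CCc1cc([C@H](CCO[Si](C(C)C)(C(C)C)C(C)C)OC#CCC=C(C)C)cc(OCOC)c1OCOC | intermediate
20 | 3-chloropropanoyl chloride | ClCCC(=O)Cl | starting material
21 | 4-chloro-1-diazobutan-2-one | ClCCC(=O)C=[N+]=[N-] | intermediate
22 | 1-diazobut-3-en-2-one | C=CC(=O)C=[N+]=[N-] | intermediate
23 | vinylketene (buta-1,3-dien-1-one, formed in the flask) | C=CC=C=O | intermediate
24 | 3-alkoxy-2-prenyl-4-vinylcyclobut-2-en-1-one, alkoxy = (S)-1-Ar-3-(triisopropylsilyloxy)propoxy, both epimers at the vinyl-bearing carbon (formed in the flask) | CC(C)=CCc1cc([C@H](CCO[Si](C(C)C)(C(C)C)C(C)C)OC2=C(CC=C(C)C)C(=O)C2C=C)cc(OCOC)c1OCOC | intermediate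
25 | 3-alkoxy-2-prenylhexa-1,3,5-trien-1-one (dienylketene, same alkoxy group, formed in the flask) | CC(C)=CCc1cc([C@H](CCO[Si](C(C)C)(C(C)C)C(C)C)O/C(=C/C=C)C(CC=C(C)C)=C=O)cc(OCOC)c1OCOC | intermediate
26 | 3-alkoxy-2-prenylcyclohexa-2,4-dien-1-one (same alkoxy group, formed in the flask) | CC(C)=CCc1cc([C@H](CCO[Si](C(C)C)(C(C)C)C(C)C)OC2=C(CC=C(C)C)C(=O)CC=C2)cc(OCOC)c1OCOC | intermediate
27 | 3-{(1S)-1-Ar-3-[(triisopropylsilyl)oxy]propoxy}-2-(3-methylbut-2-en-1-yl)phenol | CC(C)=CCc1cc([C@H](CCO[Si](C(C)C)(C(C)C)C(C)C)Oc2cccc(O)c2CC=C(C)C)cc(OCOC)c1OCOC | intermediate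
28 | methoxymethyl ether of 27 | CC(C)=CCc1cc([C@H](CCO[Si](C(C)C)(C(C)C)C(C)C)Oc2cccc(OCOC)c2CC=C(C)C)cc(OCOC)c1OCOC | intermediate
29 | (3S)-3-Ar-3-[3-(methoxymethoxy)-2-(3-methylbut-2-en-1-yl)phenoxy]propan-1-ol | CC(C)=CCc1cc([C@H](CCO)Oc2cccc(OCOC)c2CC=C(C)C)cc(OCOC)c1OCOC | intermediate
30 | (3S)-3-Ar-3-[3-(methoxymethoxy)-2-(3-methylbut-2-en-1-yl)phenoxy]propanal (formed in the flask) | CC(C)=CCc1cc([C@H](CC=O)Oc2cccc(OCOC)c2CC=C(C)C)cc(OCOC)c1OCOC | intermediate
31 | (3S)-3-Ar-3-[3-(methoxymethoxy)-2-(3-methylbut-2-en-1-yl)phenoxy]propanoic acid | CC(C)=CCc1cc([C@H](CC(=O)O)Oc2cccc(OCOC)c2CC=C(C)C)cc(OCOC)c1OCOC | intermediate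
32 | mixed anhydride of 31 with trifluoroacetic acid (formed in the flask) | CC(C)=CCc1cc([C@H](CC(=O)OC(=O)C(F)(F)F)Oc2cccc(OCOC)c2CC=C(C)C)cc(OCOC)c1OCOC | intermediate
33 | (2S)-2-Ar-7-(methoxymethoxy)-8-(3-methylbut-2-en-1-yl)-2,3-dihydro-4H-chromen-4-one | CC(C)=CCc1cc([C@@H]2CC(=O)c3ccc(OCOC)c(CC=C(C)C)c3O2)cc(OCOC)c1OCOC | intermediate
34 | (2S)-2-[3,4-dihydroxy-5-(3-methylbut-2-en-1-yl)phenyl]-7-hydroxy-8-(3-methylbut-2-en-1-yl)-2,3-dihydro-4H-chromen-4-one | CC(C)=CCc1cc([C@@H]2CC(=O)c3ccc(O)c(CC=C(C)C)c3O2)cc(O)c1O | target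

**Step count**

Total: 17 steps. Longest linear sequence: 15 steps (steps 1–9, then 12–17); steps 10 and 11 form the short diazo ketone branch.

**Steps most likely to fail**

Step 12. Vinylketene 23 may dimerise or polymerise, or the alkynyl ether may be lost by retro-ene or sigmatropic pathways, faster than the [2+2] cycloaddition, so that ring A does not form. The fallback takes ring A from a purchased arene and makes the O1–C2 bond by Mitsunobu inversion. It sets out from keto ester 8. Transfer hydrogenation with RuCl[(R,R)-TsDPEN](p-cymene) should give ethyl (3R)-3-Ar-3-hydroxypropanoate F1, LiAlH4 the (1R)-diol F2, and i-Pr3SiCl with imidazole the (1R)-mono-TIPS alcohol F3. Mitsunobu etherification of F3 (PPh3, DIAD, toluene, 0 °C) with an excess of purchased 2-iodobenzene-1,3-diol (Oc1cccc(O)c1I) should give, with inversion at C2, the (S)-2-iodophenol ether F4. Stille coupling of F4 with stannane 3 (Pd(PPh3)4, DMF) installs the C8 prenyl group and rejoins the route at phenol 27.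

Step 16. The trifluoroacetic acid released may ionise the electron-rich benzylic C2–O1 bond (β-elimination to a cinnamic acid or loss of configuration) or protonate the prenyl alkenes before the C4–C4a bond forms. The fallback replaces acylation by hydroxyalkylation and sets out from alcohol 29. Dess–Martin oxidation gives aldehyde 30, which is isolated. Me2AlCl (CH2Cl2, −78 °C), a Lewis acid that also scavenges protons, should promote intramolecular Friedel–Crafts hydroxyalkylation at C4a to the (2S)-flavan-4-ol F5 (both C4 epimers, held as the aluminium alkoxide until work-up). Oxidation of the benzylic alcohol with MnO2 (CH2Cl2) rejoins the route at flavanone 33.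

Step 9. C-alkylation of the lithium alkynyl ether by the allylic bromide may be slow, attack may occur at the tertiary terminus (SN2′), and the product may be lost by retro-ene fragmentation during the warm-up the alkylation needs. The fallback builds the C8 prenyl group after ring A and sets out from dichlorovinyl ether 15. Lithium acetylide 18, made as in step 9, is trapped at −78 °C with unhindered, symmetrical allyl bromide to give the allyl alkynyl ether F6. Under the conditions of step 12 with 22, F6 should pass through the allyl analogues of 24–26 (cyclobutenone F7, dienylketene F8, cyclohexadienone F9) to the 8-allyl phenol F10. Cross-metathesis of F10 with 2-methylbut-2-ene (second-generation Grubbs catalyst, CH2Cl2, 40 °C) converts the allyl into the prenyl group, leaves the ring B prenyl group unchanged because its exchange is degenerate, and rejoins the route at 27.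

**Further compounds**

F1 | step 12 | ethyl (3R)-3-Ar-3-hydroxypropanoate | CC(C)=CCc1cc([C@@H](CC(=O)OCC)O)cc(OCOC)c1OCOC
F2 | step 12 | (1R)-1-Ar-propane-1,3-diol | CC(C)=CCc1cc([C@@H](CCO)O)cc(OCOC)c1OCOC
F3 | step 12 | (1R)-1-Ar-3-[(triisopropylsilyl)oxy]propan-1-ol | CC(C)=CCc1cc([C@@H](CCO[Si](C(C)C)(C(C)C)C(C)C)O)cc(OCOC)c1OCOC
F4 | step 12 | 3-{(1S)-1-Ar-3-[(triisopropylsilyl)oxy]propoxy}-2-iodophenol | CC(C)=CCc1cc([C@H](CCO[Si](C(C)C)(C(C)C)C(C)C)Oc2cccc(O)c2I)cc(OCOC)c1OCOC
F5 | step 16 | (2S)-2-Ar-7-(methoxymethoxy)-8-(3-methylbut-2-en-1-yl)chroman-4-ol (both C4 epimers) | CC(C)=CCc1cc([C@@H]2CC(O)c3ccc(OCOC)c(CC=C(C)C)c3O2)cc(OCOC)c1OCOC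
F6 | step 9 | (S)-1-Ar-1-(pent-4-en-1-yn-1-yloxy)-3-[(triisopropylsilyl)oxy]propane | CC(C)=CCc1cc([C@H](CCO[Si](C(C)C)(C(C)C)C(C)C)OC#CCC=C)cc(OCOC)c1OCOC
F7 | step 9 | 3-alkoxy-2-allyl-4-vinylcyclobut-2-en-1-one (alkoxy as in 24) | CC(C)=CCc1cc([C@H](CCO[Si](C(C)C)(C(C)C)C(C)C)OC2=C(CC=C)C(=O)C2C=C)cc(OCOC)c1OCOC
F8 | step 9 | 3-alkoxy-2-allylhexa-1,3,5-trien-1-one (alkoxy as in 24) | CC(C)=CCc1cc([C@H](CCO[Si](C(C)C)(C(C)C)C(C)C)O/C(=C/C=C)C(CC=C)=C=O)cc(OCOC)c1OCOC
F9 | step 9 | 3-alkoxy-2-allylcyclohexa-2,4-dien-1-one (alkoxy as in 24) | CC(C)=CCc1cc([C@H](CCO[Si](C(C)C)(C(C)C)C(C)C)OC2=C(CC=C)C(=O)CC=C2)cc(OCOC)c1OCOC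
F10 | step 9 | 2-allyl-3-{(1S)-1-Ar-3-[(triisopropylsilyl)oxy]propoxy}phenol | CC(C)=CCc1cc([C@H](CCO[Si](C(C)C)(C(C)C)C(C)C)Oc2cccc(O)c2CC=C)cc(OCOC)c1OCOC
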